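The runs stem from a simulated flask with constants of no real substance, noise included.

I decided to reckon the south flask from one ratio read off the alpha run, with no rate constant in it.

all flasks: left-handed substrate 0.16 M; right-handed substrate 0.16 M

|  | partner | remark | time |
|---|---|---|---|
| alpha | 0.64 equiv | run made earlier |  |
| beta | 4 equiv | run made earlier |  |
| north | 3.20 equiv |  | 12 h |
| south-east | 1.60 equiv |  | 12 h |
| south | 0.540 equiv |  | 12 h |
| south-west | 0.800 equiv |  | 12 h |

| run | time / h | left-handed product / % | left-handed substrate / % |
|---|---|---|---|
| alpha | 0.500 | 10.2 | 38.7 |
| alpha | 1.00 | 16.8 | 34.7 |
| alpha | 2.50 | 22.3 | 28.8 |
| alpha | 6.00 | 23.3 | 27.1 |
| beta | 0.500 | 38.6 | 11.6 |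
| beta | 1.00 | 45.7 | 4.5 |
| beta | 2.50 | 49.0 | 1.1 |
| beta | 6.00 | 49.2 | 0.3 |

(readings scatter by 0.5 percentage points)

- all flasks from highest to lowest amount of left-handed product, in percent of the left-handed substrate and right-handed substrate together charged, at 12 h (north / south-east / south / south-west)
- the amount of left-handed product, in percent of the left-handed substrate and right-handed substrate together charged of the flask you put first, at 12 h
- the amount of left-handed product, in percent of the left-handed substrate and right-handed substrate together charged of the flask you put last, at 12 h

- partner is single-handed; left-handed substrate and right-handed substrate are mirror images of each other, charged as a racemate, each of them at the stated concentration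
- reactions considered so far: partner + left-handed substrate -> left-handed product; partner + right-handed substrate -> right-handed product; 2 partner -> self-condensation product
- the handed part of partner does not stay in what it makes, so the products of the two hands are mirror images too

First I asked what had to be known well. Time mattered little: the alpha run gained 1 percentage point between 2.50 h and 6.00 h, and 12 h is twice its last reading. That run stalled with 27.1% of left-handed substrate still there, so I took partner as the limiting reagent. The partner charge therefore mattered directly for south, since my estimate there scales with it. The scatter of 0.5 points on the last alpha reading moved south by 0.42 points.

The alpha run gave 0.728 for what I call the partner yield: left-handed product, as a fraction of the left-handed substrate charged, per equivalent of partner charged, once a flask has stopped. This lies above 0.5, so the left step took more partner than the other two steps together. That share depends on [partner] as well as on [left-handed substrate]/[right-handed substrate], since self-condensation competes for partner, and the ratio falls as the left-handed substrate goes. South held less partner than alpha, so I expected less self-condensation, less fall in that ratio and a yield slightly higher. The yield gave south 19.7% and south-west 29.1%. For north it gave 116%, above the ceiling of 50.0%, so I put north near that ceiling. Product rose with partner from alpha to beta, so I ordered the flasks by partner charge.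

The forecast gave north > south-east > south-west > south, with 49.8% and 19.5%, on the ground that “the order follows partner loading”.

The flasks gave north > south-east > south-west > south, with 49.9% and 20.0%.

    partner + left-handed substrate → left-handed product (k = 6.60 /M/h)
    partner + right-handed substrate → right-handed product (k = 1.50 /M/h)
    2 partner → self-condensation product (k = 0.780 /M/h)

In south, the left step had done half of its turnover by 0.552 h, and by 6.00 h the right step had 99.5% of its turnover behind it, with partner at 0.367% of its charge. In north, left-handed substrate was down to 0.140% at 12.0 h, while right-handed product had climbed from 32.7% to 36.9% since 6.00 h. South's own yield came to 0.742, against 0.728 from alpha. With 0.320 equiv of partner in the south recipe, the yield gives 11.6%; that flask gave 12.4%.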